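## The problem

The target, (1R,2R,4S)-2-bromo-4-[(1S,4S)-4-bromo-3,3-dimethylcyclohexyl]-1-methyl-7-oxabicyclo[2.2.1]heptane, joins two rings by one freely rotating bond, from the quaternary bridgehead C4 to C1' of a trans-4-bromo-3,3-dimethylcyclohexane. The bridgeheads C1 and C4 are locked to each other by the oxygen bridge, and the endo bromide at C2 can be derived from them through the exo/endo bias of the bicycle. Neither ring can control the other across the C4–C1' bond, so two independent sources of absolute configuration are needed. The C4' bromide is secondary and neopentyl; it cannot be made by displacement and must come from a bromonium-initiated ring closure onto the adjacent tertiary carbon. C1' and C4' are 1,4-related, and the cis and trans isomers differ only in whether bromine is equatorial or axial beside the gem-dimethyl group, so the trans relation is not a thermodynamic gift. Both secondary bromides exclude strong base, reducing metals, tin hydrides and hydrogenolysis catalysts, and the two tertiary C–O bonds of the strained ether exclude strong acid late in the route. The enabling feature is that O7, C1, C2, C3 and C4 are the imprint of a furan: C1 and C4 are its α-carbons and C2 and C3 its β-carbons. A 3-bromofuran therefore fixes the bromine locant before the ring is built, C5–C6 is a two-carbon dienophile, and exo delivery of hydrogen to the C2=C3 vinyl bromide leaves bromine endo.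

## Retrosynthesis

**18 to 16 and 15.** C5 of target 18 is unsubstituted, so a carboxyl group can sit there during ring formation. Cutting C5–CO2H gives acid 16 and its trifluoroethyl ester 15. A carboxyl is preferred to a sulfone or nitro activating group because its removal (Barton reductive decarboxylation with a thiol) needs neither stannane nor dissolving metal. The forward step must generate a secondary radical at C5 and quench it with hydrogen without touching either C–Br bond.

**15 to 14.** Removing H2 from C2–C3 gives the vinyl bromide 14. This cut is better than installing bromine on a saturated bicycle, which would need substitution at a carbon flanked by a quaternary bridgehead. The forward step asks for syn hydrogen transfer to the exo face only, by a reagent that does not cleave C–Br; diimide meets this.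

**14 to 12 and 13 (key).** Cutting C1–C6 and C4–C5 opens the carbocycle to the furan 12 and the acrylate 13. Closing the ether by C–O bond formation would require the carbocycle, two tertiary oxygenated carbons and a separate bromination. The cycloaddition makes the ring, both C–O-bearing quaternary centres and the bromine locant at once, from a flat aromatic precursor with no stereocentre in the heterocycle. The price is selection of one furan π-face. It is tempting to treat the acrylate's regiochemistry and endo/exo orientation as irrelevant because the carboxyl is excised. That is not so: a catalyst on the acrylate fixes only the configuration at the ester-bearing carbon, and for that fixed configuration each switch of regiochemistry or of endo/exo mode engages the opposite furan face and inverts both bridgeheads. The forward reaction therefore needs catalyst control of the acrylate face together with one regiochemistry and one endo/exo mode. The ester is drawn at C5, next to the cyclohexyl-bearing bridgehead, because the leading bond should form between the acrylate β-carbon and the methyl-bearing furan carbon, which is the less hindered terminus and the one activated by the neighbouring bromine.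

**12 to 11, then to 8 and 9.** Cutting the furan–C1' bond gives the C8 bromoketone 8 and 3-bromo-2-methylfuran 9, joined through carbinol 11. A cross-coupling of a cyclohexyl halide is ruled out by the two alkyl bromides. The cut reduces 12 to a ketone with one stereocentre and a purchasable furan. The forward sequence must set C1' during deoxygenation of 11, which needs 1,4-induction from the C4' bromide.

**8 to 7 and 6.** The carbonyl of 8 comes from the exocyclic methylene of 7. The C2'–C3' ring bond of 7 is cut to the open-chain bromochloride 6, in which the C–Br bond already exists and the allylsilane is the ring-closing nucleophile. The allylsilane guarantees a single, exocyclic alkene. The forward reaction must generate the bromonium ion from 6 without free electrophilic bromine and close the ring before the ion can transfer bromine to another alkene.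

**6 to 3 and 4, then 2 and 1.** Cutting the C3–C4 bond of the heptyl chain of 6 gives the triflate 3 and the allylic chloride 4. Triflate 3 comes from the bromochloro alcohol 2, made from prenol 1 by catalytic enantioselective bromochlorination. This places the only absolute stereocontrol of the cyclohexane in a known reaction of a simple allylic alcohol.

## Roads not taken

**Alternative 1:** The carbocycle is cut at C3–C4. A zinc (Reformatsky) enolate from the bromomethyl ketone (4R)-6-bromo-1-[(1S,4S)-4-bromo-3,3-dimethylcyclohexyl]-4-methyl-4-(triethylsilyloxy)hexane-1,5-dione A2 adds to the cyclohexyl ketone and gives the hydroxy ketone 5-[(1S,4S)-4-bromo-3,3-dimethylcyclohexyl]-5-hydroxy-2-methyl-2-(triethylsilyloxy)cyclohexan-1-one A1. The C1 carbinol is bought as (R)-linalool A3.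
- Merit: C1 comes from the chiral pool with no facial-selectivity question. In this respect it is safer than the chosen plan.
- Weak points: C4 is formed without control. The C2 ketone must then become an endo bromide by substitution at a carbon next to a quaternary centre. The ether must be closed between two tertiary carbinols under ionising conditions that invite elimination.
- Comparison: the chosen plan sets against the secure C1 the fact that it needs no substitution chemistry at C2 or C4 and far fewer operations after ring closure.

**Alternative 2:** The two C–O bonds are cut at the stage of a peroxide homologue. Dye-sensitised photooxygenation of the bromodiene (1S,4S)-1-bromo-4-(3-bromo-4-methylcyclohexa-1,3-dien-1-yl)-2,2-dimethylcyclohexane A5 gives the endoperoxide 5-bromo-1-[(1S,4S)-4-bromo-3,3-dimethylcyclohexyl]-4-methyl-2,3-dioxabicyclo[2.2.2]oct-5-ene A4. Alkene reduction and extrusion of one oxygen would follow.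
- Merits: it is short, needs no activating group, and fixes the bromine locant by a pre-brominated diene as the chosen plan does.
- Weak points: the oxidant is achiral and the only chirality is the remote cyclohexyl unit, so the bridgeheads would form without control. The brominated diene is deactivated and ene reactions at the allylic positions compete. The [2.2.2] alkene offers little face bias for placing bromine. Oxygen extrusion must end with bond formation at a tertiary carbon.
- Comparison: it is shorter, but it has no lever for absolute or relative control, which the chosen plan has in the chiral Lewis acid and the exo bias of the oxanorbornene.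

**Alternative 3:** The cyclohexene is cut at C3–C4 and C5–C6. Isoprene A8 adds to the Lewis acid-bound acrolein 2-[(1S,4S)-4-bromo-3,3-dimethylcyclohexyl]prop-2-enal A7 and gives (1S)-1-[(1S,4S)-4-bromo-3,3-dimethylcyclohexyl]-4-methylcyclohex-3-ene-1-carbaldehyde A6. The formyl group is then exchanged for oxygen, and a transannular bromoetherification closes the bridge with bromine anti to oxygen, that is endo.
- Merits: 2-substituted acroleins are the best-behaved substrates of catalytic asymmetric Diels–Alder chemistry. Only the dienophile face decides C4, because isoprene carries no stereo-defining group, and the later steps follow from geometry. In stereocontrol of the bicycle this road is more secure than the chosen one.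
- Weak points: the α-(sec-alkyl)acrolein is hindered. It must be built from the same bromocyclohexyl dyad by a longer homologation. The formyl-to-hydroxyl exchange needs a peracid in the presence of a nucleophilic trisubstituted alkene. Electrophilic bromine is used late.
- Comparison: the chosen plan sets against this a two-step convergent union of 8 and 9, and the formation of both C–O centres and the bromine locant in one concerted step without late oxidants or electrophilic bromine. It pays with a harder facial-selection problem.

Key step: step 8

Remark on numbering: all oxabicycles are named with the locants of the target (C1 methyl-bearing bridgehead, C2 bromine-bearing carbon, C4 cyclohexyl-bearing bridgehead, O7); cyclohexyl positions carry a prime in the text.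

Assumption: an oxazaborolidinium catalyst built from (S)-α,α-diphenylprolinol is taken to steer dienes to the Cα-Si face of a bound acrylate ester; step 8 needs the Cα-Si face and therefore names the (S)-catalyst, the antipode being used should the sense be the reverse.

## Route

Step 1
Reactants: 1 3-methylbut-2-en-1-ol (prenol)
Product: 2 (2S)-2-bromo-3-chloro-3-methylbutan-1-ol
Conditions: NBS, ClTi(OiPr)3, chiral tridentate salicylaldimine–amino alcohol ligand (20 mol%), hexanes, –20 °C
Reagents that add atoms: N-bromosuccinimide, O=C1CCC(=O)N1Br; chlorotitanium triisopropoxide, CC(C)O[Ti](Cl)(OC(C)C)OC(C)C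
Why: Titanium-mediated catalytic enantioselective bromochlorination of an allylic alcohol: the alkoxide binds the ligated titanium, bromine is delivered to one alkene face and titanium-bound chloride opens the bromonium ion anti at the tertiary carbon (Markovnikov), so bromine ends at C2 with the (S) configuration fixed by the ligand antipode.

Step 2
Reactants: 2 (2S)-2-bromo-3-chloro-3-methylbutan-1-ol
Product: 3 (2S)-2-bromo-3-chloro-3-methylbutyl trifluoromethanesulfonate
Conditions: Tf2O, 2,6-lutidine, CH2Cl2, –78 °C; used at once
Reagents that add atoms: trifluoromethanesulfonic anhydride, O=S(=O)(OS(=O)(=O)C(F)(F)F)C(F)(F)F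
Why: Standard O-sulfonylation of a primary alcohol at low temperature; the β-bromine retards ionisation of the triflate and the stereocentre is not involved.

Step 3
Reactants: 3 (2S)-2-bromo-3-chloro-3-methylbutyl trifluoromethanesulfonate; 4 [2-(chloromethyl)prop-2-en-1-yl]trimethylsilane
Product: 6 [(5S)-5-bromo-6-chloro-6-methyl-2-methylideneheptyl]trimethylsilane, via the allylmagnesium chloride 5 (not isolated)
Conditions: 4, Mg, THF, 0 °C; then 3, Li2CuCl4 (5 mol%), THF, –78 → –40 °C
Reagents that add atoms: none
Why: Copper-catalysed sp3–sp3 Grignard coupling with a primary alkyl triflate, which at –78 °C should be much faster than attack at the secondary bromide or tertiary chloride; the allyl metal has two equivalent CH2 termini so only one product can form, and the C–Br stereocentre is untouched.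

Step 4
Reactants: 6 [(5S)-5-bromo-6-chloro-6-methyl-2-methylideneheptyl]trimethylsilane
Product: 7 (1S)-1-bromo-2,2-dimethyl-4-methylidenecyclohexane
Conditions: (CF3)2CHOH (0.02 M), 2,6-di-tert-butyl-4-methylpyridine, rt
Reagents that add atoms: none
Why: Solvolytic bromonium-ion cation–olefin cyclisation: in the ionising, weakly nucleophilic alcohol the tertiary chloride leaves with anchimeric assistance of the anti bromine, the allylsilane terminus opens the bromonium ion at the tertiary carbon (6-endo, chair) and loss of silicon gives only the exocyclic alkene; the C–Br bond is never broken, so the (S) configuration is carried over.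

Step 5
Reactants: 7 (1S)-1-bromo-2,2-dimethyl-4-methylidenecyclohexane
Product: 8 (4S)-4-bromo-3,3-dimethylcyclohexan-1-one
Conditions: O3, CH2Cl2–MeOH, –78 °C; then Me2S, –78 °C → rt
Reagents that add atoms: ozone, [O-][O+]=O
Why: Ozonolysis of a 1,1-disubstituted alkene with reductive work-up; the secondary bromide is inert to ozone and dimethyl sulfide.

Step 6
Reactants: 9 3-bromo-2-methylfuran; 8 (4S)-4-bromo-3,3-dimethylcyclohexan-1-one
Product: 11 (4S)-4-bromo-1-(4-bromo-5-methylfuran-2-yl)-3,3-dimethylcyclohexan-1-ol (C1 epimers), via the 5-lithiofuran 10 (not isolated)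
Conditions: 9, LDA, THF, –78 °C; then 8 premixed with LaCl3·2LiCl, THF, –78 °C; aq. NH4Cl
Reagents that add atoms: none
Why: Directed α-metalation of the furan at its only free α-position with an amide base (no bromine–lithium exchange), then lanthanide-assisted 1,2-addition to the ketone, which suppresses enolisation; the carbinol configuration is irrelevant because this centre is ionised in step 7.

Step 7
Reactants: 11 (4S)-4-bromo-1-(4-bromo-5-methylfuran-2-yl)-3,3-dimethylcyclohexan-1-ol
Product: 12 3-bromo-5-[(1S,4S)-4-bromo-3,3-dimethylcyclohexyl]-2-methylfuran
Conditions: Et3SiH, CF3CO2H, CH2Cl2, –78 → –30 °C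
Reagents that add atoms: none
Why: Ionic hydrogenation of a tertiary furfuryl alcohol through the furan-stabilised cation; the axial C3' methyl group blocks axial approach so the silane should deliver hydride equatorially, and the cation is expected to react through the chair with axial C4'–Br (no Br/axial-methyl gauche contact, C–Br dipole turned toward the cationic centre as in 4-halocyclohexanones), which puts the new hydrogen cis to bromine and the furyl group trans, setting C1' as (S).

Step 8
Reactants: 12 3-bromo-5-[(1S,4S)-4-bromo-3,3-dimethylcyclohexyl]-2-methylfuran; 13 2,2,2-trifluoroethyl prop-2-enoate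
Product: 14 2,2,2-trifluoroethyl (1R,4S,5R)-2-bromo-4-[(1S,4S)-4-bromo-3,3-dimethylcyclohexyl]-1-methyl-7-oxabicyclo[2.2.1]hept-2-ene-5-carboxylate (5-endo ester)
Conditions: 13 (3 equiv), (S)-oxazaborolidinium triflimide [from (S)-α,α-diphenylprolinol, o-tolylboroxine, Tf2NH] (20 mol%), CH2Cl2, –78 → –40 °C; Et3N quench, cold filtration
Reagents that add atoms: none
Why: The cationic boron Lewis acid binds the ester carbonyl of 13 and lowers its LUMO, so that the electron-rich furan 12 adds across its α-carbons in a concerted, asynchronous, suprafacial [4+2] cycloaddition; the closest known reaction type is the oxazaborolidinium-catalysed Diels–Alder reaction of furans with trifluoroethyl acrylate. The one ring that closes is the six-membered carbocycle C1–C6, formed by intermolecular [4+2] annulation with the furan oxygen left as the one-atom bridge and the former β-carbons as the C2=C3 vinyl bromide. C5 is set by the catalyst, which leaves only the Si face of the acrylate α-carbon open. C1 and C4 are set together by the furan face that is engaged, and this face follows from the C5 configuration only through the regiochemistry and the endo or exo mode, so all three must be controlled. The leading bond should form between the acrylate β-carbon and the methyl-bearing furan carbon, the less hindered terminus and the one activated by the adjacent bromine (as in 2-halodienes), which places the ester at C5. Endo orientation is expected under kinetic control at low temperature with a Lewis acid-bound ester. The remote cyclohexyl stereocentres exert no influence, so the furan π-face selectivity that the step needs rests on catalyst face control combined with this regio- and endo-preference. The bromine substituent makes the cycloaddition more exergonic than for a plain dialkylfuran, and the adduct is kept cold and reduced at once to forestall cycloreversion.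

Step 9
Reactants: 14 2,2,2-trifluoroethyl (1R,4S,5R)-2-bromo-4-[(1S,4S)-4-bromo-3,3-dimethylcyclohexyl]-1-methyl-7-oxabicyclo[2.2.1]hept-2-ene-5-carboxylate
Product: 15 2,2,2-trifluoroethyl (1R,2R,4S,5R)-2-bromo-4-[(1S,4S)-4-bromo-3,3-dimethylcyclohexyl]-1-methyl-7-oxabicyclo[2.2.1]heptane-5-carboxylate (2-endo bromide)
Conditions: KO2CN=NCO2K, AcOH (slow addition), CH2Cl2, –20 → 0 °C
Reagents that add atoms: none
Why: Diimide reduction: concerted syn transfer of two hydrogens to the strained alkene from the exo (oxygen-bridge) face, the endo face being shielded by the C5–C6 bridge and its endo ester, so both new hydrogens are exo and bromine is left endo (2R); the reagent does not cleave C–Br bonds and works below the temperature of cycloreversion.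

Step 10
Reactants: 15 2,2,2-trifluoroethyl (1R,2R,4S,5R)-2-bromo-4-[(1S,4S)-4-bromo-3,3-dimethylcyclohexyl]-1-methyl-7-oxabicyclo[2.2.1]heptane-5-carboxylate
Product: 16 (1R,2R,4S,5R)-2-bromo-4-[(1S,4S)-4-bromo-3,3-dimethylcyclohexyl]-1-methyl-7-oxabicyclo[2.2.1]heptane-5-carboxylic acid
Conditions: LiOH, THF–H2O, 0 °C; then 1 M HCl
Reagents that add atoms: lithium hydroxide, [Li+].[OH-]
Why: Saponification of an activated trifluoroethyl ester, fast at 0 °C; the carboxylate formed resists α-deprotonation and hence β-elimination of the bridging oxygen, and any epimerisation at C5 is without consequence.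

Step 11
Reactants: 16 (1R,2R,4S,5R)-2-bromo-4-[(1S,4S)-4-bromo-3,3-dimethylcyclohexyl]-1-methyl-7-oxabicyclo[2.2.1]heptane-5-carboxylic acid
Product: 18 (1R,2R,4S)-2-bromo-4-[(1S,4S)-4-bromo-3,3-dimethylcyclohexyl]-1-methyl-7-oxabicyclo[2.2.1]heptane, via the Barton ester 17 (not isolated)
Conditions: N-hydroxypyridine-2-thione, DCC, DMAP (cat.), CH2Cl2, rt, dark; then t-BuSH, hν (visible), rt
Reagents that add atoms: none
Why: Barton reductive decarboxylation: the thiohydroxamate ester fragments under light with loss of CO2 to a secondary C5 radical, which takes hydrogen from the thiol; no stannane or metal is present, so both alkyl bromides survive, and C5 ceases to be a stereocentre.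

## Compound list

1 | 3-methylbut-2-en-1-ol (prenol) | CC(C)=CCO | starting material
2 | (2S)-2-bromo-3-chloro-3-methylbutan-1-ol | OC[C@H](Br)C(C)(C)Cl | intermediate
3 | (2S)-2-bromo-3-chloro-3-methylbutyl trifluoromethanesulfonate | O=S(=O)(OC[C@H](Br)C(C)(C)Cl)C(F)(F)F | intermediate
4 | [2-(chloromethyl)prop-2-en-1-yl]trimethylsilane | C[Si](C)(C)CC(=C)CCl | starting material
5 | chlorido{2-[(trimethylsilyl)methyl]prop-2-en-1-yl}magnesium | C[Si](C)(C)CC(=C)C[Mg]Cl | intermediate
6 | [(5S)-5-bromo-6-chloro-6-methyl-2-methylideneheptyl]trimethylsilane | C[Si](C)(C)CC(=C)CC[C@H](Br)C(C)(C)Cl | intermediate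
7 | (1S)-1-bromo-2,2-dimethyl-4-methylidenecyclohexane | C=C1CC[C@H](Br)C(C)(C)C1 | intermediate
8 | (4S)-4-bromo-3,3-dimethylcyclohexan-1-one | O=C1CC[C@H](Br)C(C)(C)C1 | intermediate
9 | 3-bromo-2-methylfuran | Cc1occc1Br | starting material
10 | (4-bromo-5-methylfuran-2-yl)lithium | [Li]c1cc(Br)c(C)o1 | intermediate
11 | (4S)-4-bromo-1-(4-bromo-5-methylfuran-2-yl)-3,3-dimethylcyclohexan-1-ol (C1 epimers) | CC1(C)CC(O)(c2cc(Br)c(C)o2)CC[C@@H]1Br | intermediate
12 | 3-bromo-5-[(1S,4S)-4-bromo-3,3-dimethylcyclohexyl]-2-methylfuran | CC1(C)C[C@@H](c2cc(Br)c(C)o2)CC[C@@H]1Br | intermediate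
13 | 2,2,2-trifluoroethyl prop-2-enoate | C=CC(=O)OCC(F)(F)F | starting material
14 | 2,2,2-trifluoroethyl (1R,4S,5R)-2-bromo-4-[(1S,4S)-4-bromo-3,3-dimethylcyclohexyl]-1-methyl-7-oxabicyclo[2.2.1]hept-2-ene-5-carboxylate | CC1(C)C[C@@H]([C@@]23[C@H](C(=O)OCC(F)(F)F)C[C@@](C)(O2)C(Br)=C3)CC[C@@H]1Br | intermediate
15 | 2,2,2-trifluoroethyl (1R,2R,4S,5R)-2-bromo-4-[(1S,4S)-4-bromo-3,3-dimethylcyclohexyl]-1-methyl-7-oxabicyclo[2.2.1]heptane-5-carboxylate | CC1(C)C[C@@H]([C@@]23[C@H](C(=O)OCC(F)(F)F)C[C@@](C)(O2)[C@H](Br)C3)CC[C@@H]1Br | intermediate
16 | (1R,2R,4S,5R)-2-bromo-4-[(1S,4S)-4-bromo-3,3-dimethylcyclohexyl]-1-methyl-7-oxabicyclo[2.2.1]heptane-5-carboxylic acid | CC1(C)C[C@@H]([C@@]23[C@H](C(=O)O)C[C@@](C)(O2)[C@H](Br)C3)CC[C@@H]1Br | intermediate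
17 | 2-sulfanylidenepyridin-1(2H)-yl (1R,2R,4S,5R)-2-bromo-4-[(1S,4S)-4-bromo-3,3-dimethylcyclohexyl]-1-methyl-7-oxabicyclo[2.2.1]heptane-5-carboxylate | CC1(C)C[C@@H]([C@@]23[C@H](C(=O)ON4C=CC=CC4=S)C[C@@](C)(O2)[C@H](Br)C3)CC[C@@H]1Br | intermediate
18 | (1R,2R,4S)-2-bromo-4-[(1S,4S)-4-bromo-3,3-dimethylcyclohexyl]-1-methyl-7-oxabicyclo[2.2.1]heptane | CC1(C)C[C@@H]([C@@]23CC[C@@](C)(O2)[C@H](Br)C3)CC[C@@H]1Br | target

## Step count and risks

Total steps: 11. Longest linear sequence: 11 steps (1 to 18); compounds 4, 9 and 13 enter as purchased.

**Step 8 (key step).** Three things may go wrong: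
- Conversion may stall, because both reacting furan carbons are fully substituted and the cycloaddition is reversible.
- The strongly acidic catalyst may degrade the electron-rich furan or ionise a tertiary C–O bond of the adduct.
- Furan-face selectivity may leak through an exo or a C6-ester transition state, each of which inverts both bridgeheads even when the acrylate face is perfectly controlled.

The resulting bridgehead epimers are diastereomers of 14 and can be separated, at a cost in material. Fallback, from 12 back to 16: face control is moved from a catalyst to a covalent auxiliary. Furan 12 is combined with the acrylate of (S)-pantolactone, (3S)-4,4-dimethyl-2-oxooxolan-3-yl prop-2-enoate F1, under a stoichiometric chelating Lewis acid (TiCl4, CH2Cl2, –78 °C). This should give the auxiliary ester (3S)-4,4-dimethyl-2-oxooxolan-3-yl (1R,4S,5R)-2-bromo-4-[(1S,4S)-4-bromo-3,3-dimethylcyclohexyl]-1-methyl-7-oxabicyclo[2.2.1]hept-2-ene-5-carboxylate F2. Its crystalline diastereomers can be purified. Diimide reduction as in step 9 gives the saturated ester (3S)-4,4-dimethyl-2-oxooxolan-3-yl (1R,2R,4S,5R)-2-bromo-4-[(1S,4S)-4-bromo-3,3-dimethylcyclohexyl]-1-methyl-7-oxabicyclo[2.2.1]heptane-5-carboxylate F3, and LiOH hydrolysis returns to 16.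

**Step 7.** The 1,4-induction may be weak: hydride delivery through the chair with equatorial bromine gives the cis epimer, and the acid may attack the furan. Fallback, from 11 back to 12: dehydration of 11 with methyl N-(triethylammoniosulfonyl)carbamate should give 3-bromo-5-[(4S)-4-bromo-5,5-dimethylcyclohex-1-en-1-yl]-2-methylfuran F4. Iridium-catalysed asymmetric hydrogenation with a chiral phosphino-oxazoline ligand then sets C1' under reagent control. The catalyst must overrule this alkene's own preference to take up hydrogen anti to the axial methyl group.

**Step 3.** Elimination or halogen–metal exchange at the β-bromo triflate may outrun coupling, and the allylic Grignard reagent may homocouple. Fallback, from 3 back to 6: the allylsilane is built after the C–C bond. Alkylation of the lithium enolate of methyl acetate with 3 (THF, –78 °C) gives methyl (4S)-4-bromo-5-chloro-5-methylhexanoate F5. Double addition of Me3SiCH2MgCl/CeCl3 gives (5S)-5-bromo-6-chloro-6-methyl-1-(trimethylsilyl)-2-[(trimethylsilyl)methyl]heptan-2-ol F6. Peterson elimination on silica gel then gives 6.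

**Step 4.** Enantiomeric purity may erode through bromonium transfer between alkenes before ring closure, and acid released in the medium may protodesilylate the allylsilane. Fallback, from 3 back to 8: the terminator is changed to a β-keto ester enol. γ-Alkylation of the dianion of allyl acetoacetate with 3 gives prop-2-en-1-yl (6S)-6-bromo-7-chloro-7-methyl-3-oxooctanoate F7. The same solvolysis closes the ring through the enol carbon to prop-2-en-1-yl (3S)-3-bromo-2,2-dimethyl-6-oxocyclohexane-1-carboxylate F8. Palladium-catalysed deallylative decarboxylation (Pd(PPh3)4, morpholine, rt) gives 8 directly.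

**Step 9.** Hydrogen transfer to the trisubstituted bromoalkene may be slow enough for cycloreversion of 14 to compete. Fallback, from 14 back to 15: a manganese-catalysed hydrogen-atom-transfer hydrogenation (Mn(dpm)3, PhSiH3, t-BuOOH, i-PrOH), which is known to turn haloalkenes into haloalkanes. The hydrogen atom adds at C3 and the α-bromo radical at C2 is quenched from the exo face, giving 15 with no new intermediate.

## Further compounds

F1 | step 8 | (3S)-4,4-dimethyl-2-oxooxolan-3-yl prop-2-enoate | C=CC(=O)O[C@@H]1C(=O)OCC1(C)C
F2 | step 8 | (3S)-4,4-dimethyl-2-oxooxolan-3-yl (1R,4S,5R)-2-bromo-4-[(1S,4S)-4-bromo-3,3-dimethylcyclohexyl]-1-methyl-7-oxabicyclo[2.2.1]hept-2-ene-5-carboxylate | CC1(C)C[C@@H]([C@@]23[C@H](C(=O)O[C@@H]4C(=O)OCC4(C)C)C[C@@](C)(O2)C(Br)=C3)CC[C@@H]1Br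
F3 | step 8 | (3S)-4,4-dimethyl-2-oxooxolan-3-yl (1R,2R,4S,5R)-2-bromo-4-[(1S,4S)-4-bromo-3,3-dimethylcyclohexyl]-1-methyl-7-oxabicyclo[2.2.1]heptane-5-carboxylate | CC1(C)C[C@@H]([C@@]23[C@H](C(=O)O[C@@H]4C(=O)OCC4(C)C)C[C@@](C)(O2)[C@H](Br)C3)CC[C@@H]1Br
F4 | step 7 | 3-bromo-5-[(4S)-4-bromo-5,5-dimethylcyclohex-1-en-1-yl]-2-methylfuran | Cc1oc(C2=CC[C@H](Br)C(C)(C)C2)cc1Br
F5 | step 3 | methyl (4S)-4-bromo-5-chloro-5-methylhexanoate | COC(=O)CC[C@H](Br)C(C)(C)Cl
F6 | step 3 | (5S)-5-bromo-6-chloro-6-methyl-1-(trimethylsilyl)-2-[(trimethylsilyl)methyl]heptan-2-ol | C[Si](C)(C)CC(O)(C[Si](C)(C)C)CC[C@H](Br)C(C)(C)Cl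
F7 | step 4 | prop-2-en-1-yl (6S)-6-bromo-7-chloro-7-methyl-3-oxooctanoate | C=CCOC(=O)CC(=O)CC[C@H](Br)C(C)(C)Cl
F8 | step 4 | prop-2-en-1-yl (3S)-3-bromo-2,2-dimethyl-6-oxocyclohexane-1-carboxylate | C=CCOC(=O)C1C(=O)CC[C@H](Br)C1(C)C
F0 | step 9 | none | none
A1 | alternative 1 | 5-[(1S,4S)-4-bromo-3,3-dimethylcyclohexyl]-5-hydroxy-2-methyl-2-(triethylsilyloxy)cyclohexan-1-one | CC1(C)C[C@@H]([C@]2(O)CC[C@@](C)(O[Si](CC)(CC)CC)C(=O)C2)CC[C@@H]1Br
A2 | alternative 1 | (4R)-6-bromo-1-[(1S,4S)-4-bromo-3,3-dimethylcyclohexyl]-4-methyl-4-(triethylsilyloxy)hexane-1,5-dione | CC1(C)C[C@@H](C(=O)CC[C@@](C)(O[Si](CC)(CC)CC)C(=O)CBr)CC[C@@H]1Br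
A3 | alternative 1 | (3R)-3,7-dimethylocta-1,6-dien-3-ol ((R)-linalool) | CC(C)=CCC[C@@](C)(O)C=C
A4 | alternative 2 | 5-bromo-1-[(1S,4S)-4-bromo-3,3-dimethylcyclohexyl]-4-methyl-2,3-dioxabicyclo[2.2.2]oct-5-ene | CC1(C)C[C@@H]([C@@]23CC[C@@](C)(OO2)C(Br)=C3)CC[C@@H]1Br
A5 | alternative 2 | (1S,4S)-1-bromo-4-(3-bromo-4-methylcyclohexa-1,3-dien-1-yl)-2,2-dimethylcyclohexane | CC1(C)C[C@@H](C2=CC(Br)=C(C)CC2)CC[C@@H]1Br
A6 | alternative 3 | (1S)-1-[(1S,4S)-4-bromo-3,3-dimethylcyclohexyl]-4-methylcyclohex-3-ene-1-carbaldehyde | CC1(C)C[C@@H]([C@]2(C=O)CCC(C)=CC2)CC[C@@H]1Br
A7 | alternative 3 | 2-[(1S,4S)-4-bromo-3,3-dimethylcyclohexyl]prop-2-enal | CC1(C)C[C@@H](C(=C)C=O)CC[C@@H]1Br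
A8 | alternative 3 | 2-methylbuta-1,3-diene (isoprene) | C=CC(C)=C
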